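**Retrosynthetic overview**
- Target ⇒ ring-A o-quinone. In one redox-neutral operation the o-quinone tautomerizes to a p-quinone methide, the C-5 hydroxyl adds 1,6 to close the oxane, and the liberated catechol is chelated as a cyclic borate (ring A = the aryl ring on the oxane).
- o-Quinone ⇒ C2-symmetric (3S,5S)-octahydrocurcumin by Teuber ortho-oxygenation of one of its two homotopic guaiacol rings. This installs the extra ring-A oxygen and the oxidation level needed for ring closure.
- Diol ⇒ tetrahydrocurcumin by anti-selective double asymmetric hydrogenation, which sets both carbinol centres; the third centre follows from them under thermodynamic control.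
- Ring order: no ring is formed in steps 1 and 2. In step 3 the oxane ring and the five-membered dioxaborole ring close in the same operation; the boracycle is opened again on acid work-up.

Assumption: tetrahydrocurcumin, sold in bulk as a cosmetic antioxidant and one hydrogenation away from curcumin, is taken as a cheap commercial starting material.

**Step 1**
Reactants: 1 tetrahydrocurcumin [1,7-bis(4-hydroxy-3-methoxyphenyl)heptane-3,5-dione]
Product: 2 (3S,5S)-1,7-bis(4-hydroxy-3-methoxyphenyl)heptane-3,5-diol
Conditions: [RuCl(p-cymene)((S)-BINAP)]Cl (1 mol%), H2 (70 atm), MeOH, 50 °C, 36 h; recrystallization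
Reagents that add atoms: none
Why: Noyori asymmetric hydrogenation of a 1,3-diketone reduces the first carbonyl under catalyst control and the resulting β-hydroxy ketone again in the matched sense, so the (S)-ligand gives the anti (3S,5S)-diol (same sense as acetylacetone, where the (R)-ligand gives the (R,R)-diol), with residual stereo-errors ending up mainly as the meso diol that crystallization removes.

**Step 2**
Reactants: 2 (3S,5S)-1,7-bis(4-hydroxy-3-methoxyphenyl)heptane-3,5-diol
Product: 3 5-[(3S,5S)-3,5-dihydroxy-7-(4-hydroxy-3-methoxyphenyl)heptyl]-3-methoxycyclohexa-3,5-diene-1,2-dione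
Conditions: K2[ON(SO3)2] (Fremy's salt, 1.5 equiv), KH2PO4 (aq, pH 6)–acetone 3:1, 0 °C, 40 min; cold EtOAc extraction, crude used at once
Reagents that add atoms: potassium nitrosodisulfonate (Fremy's salt), [K+].[K+].[O]N(S(=O)(=O)[O-])S(=O)(=O)[O-]
Why: Teuber oxidation, in which one nitrosodisulfonate radical removes the phenolic hydrogen and a second couples at the only free ortho C–H (para is blocked, the methoxy-bearing carbon is not attacked) to give the 3-methoxy-1,2-quinone without touching the secondary alcohols or the stereocentres; the two rings of 2 are homotopic, so mono-oxidation gives one compound, with a statistical ceiling near 50% per pass and unreacted 2 recycled.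

**Step 3**
Reactants: 3 5-[(3S,5S)-3,5-dihydroxy-7-(4-hydroxy-3-methoxyphenyl)heptyl]-3-methoxycyclohexa-3,5-diene-1,2-dione
Product: 6 (2S,4R,6S)-2-(3,4-dihydroxy-5-methoxyphenyl)-6-[2-(4-hydroxy-3-methoxyphenyl)ethyl]oxan-4-ol, via p-quinone methide 4 (not isolated), via cyclic borate 5 (not isolated)
Conditions: Na2B4O7–B(OH)3 buffer (0.2 M, pH 8.5)–MeCN 4:1, degassed, Ar, 0 to 25 °C, 3 h; then 1 M HCl to pH 1.5, 25 °C, 2 h
Reagents that add atoms: none
Why: Proposed new method: base-catalysed tautomerization of the 4-alkyl-1,2-quinone to its p-quinone methide 4 (a known isomerization of 4-alkyl-o-quinones with a benzylic C–H) is followed by six-membered intramolecular 1,6-oxa-addition of the C-5 hydroxyl (closest known reaction type: oxa-1,6-conjugate addition of alcohols to p-quinone methides, as in lignin chemistry), which re-aromatizes ring A to a catechol that borate chelates at once as boracycle 5 and so shields from redox exchange with unreacted quinone; acidification frees boric acid and lets the p-hydroxybenzylic C–O bond ionize reversibly, so the new stereocentre C-2 settles under thermodynamic control as the all-equatorial 2,4,6-cis oxane dictated by the two carbinol centres.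

**Compound list**
1 | tetrahydrocurcumin, 1,7-bis(4-hydroxy-3-methoxyphenyl)heptane-3,5-dione | COc1cc(CCC(=O)CC(=O)CCc2ccc(O)c(OC)c2)ccc1O | starting material
2 | (3S,5S)-1,7-bis(4-hydroxy-3-methoxyphenyl)heptane-3,5-diol, (3S,5S)-octahydrocurcumin | COc1cc(CC[C@H](O)C[C@@H](O)CCc2ccc(O)c(OC)c2)ccc1O | intermediate
3 | 5-[(3S,5S)-3,5-dihydroxy-7-(4-hydroxy-3-methoxyphenyl)heptyl]-3-methoxycyclohexa-3,5-diene-1,2-dione (ring-A o-quinone) | COc1cc(CC[C@H](O)C[C@@H](O)CCC2=CC(=O)C(=O)C(OC)=C2)ccc1O | intermediate
4 | 4-[(3S,5S)-3,5-dihydroxy-7-(4-hydroxy-3-methoxyphenyl)heptylidene]-2-hydroxy-6-methoxycyclohexa-2,5-dien-1-one (p-quinone methide, alkene geometry not defined) | COc1cc(CC[C@H](O)C[C@@H](O)CC=C2C=C(O)C(=O)C(OC)=C2)ccc1O | intermediate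
5 | sodium 2,2-dihydroxy-6-[(2S,4R,6S)-4-hydroxy-6-[2-(4-hydroxy-3-methoxyphenyl)ethyl]oxan-2-yl]-4-methoxy-1,3,2-benzodioxaborol-2-uide (borate chelate of the ring-A catechol) | COc1cc(CC[C@H]2C[C@@H](O)C[C@@H](c3cc4O[B-](O)(O)Oc4c(OC)c3)O2)ccc1O.[Na+] | intermediate
6 | (2S,4R,6S)-2-(3,4-dihydroxy-5-methoxyphenyl)-6-[2-(4-hydroxy-3-methoxyphenyl)ethyl]oxan-4-ol | COc1cc(CC[C@H]2C[C@@H](O)C[C@@H](c3cc(O)c(O)c(OC)c3)O2)ccc1O | target

**Totals**
Total step count: 3. Longest linear sequence: 3 steps (1 → 2 → 3 → 6).

**Steps most likely to fail**

Step 3 (highest risk). Before the oxane closes, the quinone or its methide may be lost by hydration, by loss of a C-2 proton to the styrene, by 1,4-addition of the C-3 hydroxyl to the quinone ring (chroman), or by oligomerization. The fallback uncouples ring closure from isomerization and sets out from 3. Compound 3 is isomerized in dry methanol with catalytic Et3N under argon, so that the solvent rather than the chain hydroxyl captures the quinone methide. This gives the benzylic methyl ether 5-[(3R,5S)-3,5-dihydroxy-7-(4-hydroxy-3-methoxyphenyl)-1-methoxyheptyl]-3-methoxybenzene-1,2-diol F4, as both C-1 epimers; the carbinol centres are spatially unchanged and the C-3 descriptor changes only formally. This catechol is purified and treated with catalytic TsOH in MeCN at 25 °C. SN1 ionization of the p-hydroxybenzyl ether and capture by the C-5 hydroxyl then close the oxane under thermodynamic control with loss of methanol, coming back to the route at 6.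

Step 2. The risks are double oxidation to the bis-quinone, the statistical ceiling, and premature isomerization while oxidant is still present. The fallback introduces the oxygen through carbon and sets out from 2. Magnesium-mediated ortho-formylation (MgCl2, Et3N, paraformaldehyde, MeCN, reflux) gives the mono-salicylaldehyde 5-[(3S,5S)-3,5-dihydroxy-7-(4-hydroxy-3-methoxyphenyl)heptyl]-2-hydroxy-3-methoxybenzaldehyde F2, which is bench-stable and separable from 2 and the dialdehyde. Dakin oxidation (H2O2, aqueous NaOH, 0 °C) converts it with loss of formate into the catechol 5-[(3S,5S)-3,5-dihydroxy-7-(4-hydroxy-3-methoxyphenyl)heptyl]-3-methoxybenzene-1,2-diol F3. NaIO4 (1.0 equiv, pH 5, 0 °C) then oxidizes only the catechol ring and returns to the route at 3.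

Step 1. The risks are catalyst inhibition by the four acidic O–H groups, an incomplete second reduction, or a poor anti:syn ratio. The fallback replaces double catalyst control by one enzymatic reduction followed by substrate control and sets out from 1. One carbonyl is reduced with an NADPH-dependent ketoreductase (glucose/glucose dehydrogenase recycling, pH 7 buffer–DMSO, 30 °C) to (5S)-5-hydroxy-1,7-bis(4-hydroxy-3-methoxyphenyl)heptan-3-one F1. The second carbinol is then set 1,3-anti by intramolecular hydride delivery with Me4NBH(OAc)3 (MeCN–AcOH, −30 °C, Evans–Saksena reduction), coming back to the route at 2.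

**Further compounds**
F1 | step 1 | (5S)-5-hydroxy-1,7-bis(4-hydroxy-3-methoxyphenyl)heptan-3-one | COc1cc(CC[C@H](O)CC(=O)CCc2ccc(O)c(OC)c2)ccc1O
F2 | step 2 | 5-[(3S,5S)-3,5-dihydroxy-7-(4-hydroxy-3-methoxyphenyl)heptyl]-2-hydroxy-3-methoxybenzaldehyde | COc1cc(CC[C@H](O)C[C@@H](O)CCc2cc(C=O)c(O)c(OC)c2)ccc1O
F3 | step 2 | 5-[(3S,5S)-3,5-dihydroxy-7-(4-hydroxy-3-methoxyphenyl)heptyl]-3-methoxybenzene-1,2-diol | COc1cc(CC[C@H](O)C[C@@H](O)CCc2cc(O)c(O)c(OC)c2)ccc1O
F4 | step 3 | 5-[(3R,5S)-3,5-dihydroxy-7-(4-hydroxy-3-methoxyphenyl)-1-methoxyheptyl]-3-methoxybenzene-1,2-diol (C-1 epimers) | COc1cc(CC[C@H](O)C[C@@H](O)CC(OC)c2cc(O)c(O)c(OC)c2)ccc1O
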